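**Retrosynthetic overview**

- The strategy rests on furan C3, an unsubstituted CH between the aryl-bearing C2 and the chain-bearing C4. It is supplied as the carbon of trimethylsilyldiazomethane, which converts α-alkoxy ketone 25 into an alkylidene carbene that inserts into the benzylic ether C–H bond (new C3=C4 and C2–C3 bonds).
- The furan is the only ring made. It closes first as 2,5-dihydrofuran 30 and is then aromatised with DDQ; ester hydrolysis and cleavage of two MOM acetals finish the route.
- Ketone 25 comes from aldehyde 16 and an alkoxymethyllithium (from stannane 22, made from 2,5-dihydroxybenzaldehyde), followed by oxidation.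
- Aldehyde 16 comes from two Evans alkylations on a six-carbon backbone: methylation (C2) of a hept-6-enoyl imide, cleavage of the alkene to the acid, a second imide and prenylation (C5).

Key step: step 14

Remarks on the chemistry:
- The carbinol carbon of 24 and the ring CH(Ar) of 30 form as epimer mixtures, are left undefined in the SMILES, and are both erased later.
- Hept-6-enoic acid is the backbone, so that the alkene is cleaved to the carboxyl group in one step.
- Ketone 25 is assembled by C–C bond formation, because a metal-carbenoid O–H insertion on the corresponding diazoketone would compete with cyclopropanation of the well-placed prenyl alkene.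
- The MOM groups are removed in isopropanol/water, because HCl in methanol would re-esterify the free acid.
- Tributyl(iodomethyl)stannane 20 is taken as a commercial reagent.

**Route**

Step 1
Reactants: 1 hept-6-enoic acid; 2 (R)-4-benzyl-1,3-oxazolidin-2-one
Product: 4 (4R)-4-benzyl-3-(hept-6-enoyl)-1,3-oxazolidin-2-one, via mixed pivalic anhydride 3 (not isolated)
Conditions: PivCl, Et3N, THF, −20 °C; then LiCl, 2, −20 °C → rt
Reagents that add atoms: none
Why: N-acylation of the oxazolidinone through the mixed pivalic anhydride is the standard way to attach an Evans auxiliary to an unhindered acid and forms no stereocentre.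

Step 2
Reactants: 4 (4R)-4-benzyl-3-(hept-6-enoyl)-1,3-oxazolidin-2-one
Product: 6 (4R)-4-benzyl-3-[(2R)-2-methylhept-6-enoyl]-1,3-oxazolidin-2-one, via sodium Z-enolate 5 (not isolated)
Conditions: NaN(SiMe3)2, THF, −78 °C; then MeI, −78 °C
Reagents that add atoms: iodomethane, CI
Why: Evans asymmetric alkylation, in which the chelated Z-enolate is methylated on the face away from the benzyl group of the (4R)-auxiliary, sets C2 as R, and the minor diastereomer should be removable by chromatography.

Step 3
Reactants: 6 (4R)-4-benzyl-3-[(2R)-2-methylhept-6-enoyl]-1,3-oxazolidin-2-one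
Product: 7 methyl (2R)-2-methylhept-6-enoate
Conditions: MeMgBr, MeOH, CH2Cl2, 0 °C (MeOMgBr formed in the flask)
Reagents that add atoms: methanol, CO
Why: Transesterification of the imide with bromomagnesium methoxide attacks the exocyclic carbonyl, releases the auxiliary and is mild enough not to epimerise the α-methyl centre.

Step 4
Reactants: 7 methyl (2R)-2-methylhept-6-enoate
Product: 8 (5R)-6-methoxy-5-methyl-6-oxohexanoic acid
Conditions: RuCl3·xH2O (cat.), NaIO4, EtOAc/MeCN/H2O, rt
Reagents that add atoms: sodium periodate, [Na+].[O-]I(=O)(=O)=O; water, O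
Why: Ruthenium tetroxide-catalysed oxidative cleavage converts the terminal alkene into the carboxylic acid with loss of one carbon, and no other oxidisable group is present at this stage.

Step 5
Reactants: 8 (5R)-6-methoxy-5-methyl-6-oxohexanoic acid; 9 (S)-4-benzyl-1,3-oxazolidin-2-one
Product: 11 methyl (2R)-6-[(4S)-4-benzyl-2-oxo-1,3-oxazolidin-3-yl]-2-methyl-6-oxohexanoate, via mixed pivalic anhydride 10 (not isolated)
Conditions: PivCl, Et3N, THF, −20 °C; then LiCl, 9, −20 °C → rt
Reagents that add atoms: none
Why: The same mixed-anhydride N-acylation, now with the (4S)-auxiliary, is non-enolising and leaves the methyl ester and its α-centre untouched.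

Step 6
Reactants: 11 methyl (2R)-6-[(4S)-4-benzyl-2-oxo-1,3-oxazolidin-3-yl]-2-methyl-6-oxohexanoate; 12 1-bromo-3-methylbut-2-ene (prenyl bromide)
Product: 14 methyl (2R,5R)-5-{[(4S)-4-benzyl-2-oxo-1,3-oxazolidin-3-yl]carbonyl}-2,8-dimethylnon-7-enoate, via sodium Z-enolate 13 (not isolated)
Conditions: NaN(SiMe3)2, THF, −78 °C; then 12, −78 → −40 °C
Reagents that add atoms: none
Why: Evans asymmetric alkylation, in which the base removes the more acidic imide α-proton in preference to the ester α-proton and the chelated Z-enolate takes the allylic bromide on the face opposite the benzyl group of the (4S)-auxiliary, sets C5 as R.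

Step 7
Reactants: 14 methyl (2R,5R)-5-{[(4S)-4-benzyl-2-oxo-1,3-oxazolidin-3-yl]carbonyl}-2,8-dimethylnon-7-enoate
Product: 15 methyl (2R,5R)-5-(hydroxymethyl)-2,8-dimethylnon-7-enoate
Conditions: NaBH4, THF/H2O, 0 °C → rt
Reagents that add atoms: none
Why: Reductive removal of the auxiliary with NaBH4 in wet THF reduces the activated imide carbonyl to the primary alcohol, while a simple methyl ester is not reduced under these conditions.

Step 8
Reactants: 15 methyl (2R,5R)-5-(hydroxymethyl)-2,8-dimethylnon-7-enoate
Product: 16 methyl (2R,5R)-5-formyl-2,8-dimethylnon-7-enoate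
Conditions: Dess–Martin periodinane, NaHCO3, CH2Cl2, 0 °C → rt; used at once
Reagents that add atoms: none
Why: Buffered Dess–Martin oxidation gives the α-branched aldehyde under non-basic conditions that should not epimerise C5.

Step 9
Reactants: 17 2,5-dihydroxybenzaldehyde
Product: 18 2,5-bis(methoxymethoxy)benzaldehyde
Conditions: MOMCl, i-Pr2NEt, CH2Cl2, 0 °C → rt
Reagents that add atoms: chloromethyl methyl ether, COCCl
Why: O-alkylation of both phenols gives acetals that withstand the organolithium, hydride, base and DDQ steps ahead.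

Step 10
Reactants: 18 2,5-bis(methoxymethoxy)benzaldehyde
Product: 19 [2,5-bis(methoxymethoxy)phenyl]methanol
Conditions: NaBH4, MeOH, 0 °C
Reagents that add atoms: none
Why: Borohydride reduction of the aryl aldehyde to the benzylic alcohol is chemoselective and leaves the MOM acetals intact.

Step 11
Reactants: 19 [2,5-bis(methoxymethoxy)phenyl]methanol; 20 tributyl(iodomethyl)stannane
Product: 22 tributyl({[2,5-bis(methoxymethoxy)phenyl]methoxy}methyl)stannane, via sodium benzylic alkoxide 21 (not isolated)
Conditions: NaH, THF/DMF, 0 °C; then 20, rt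
Reagents that add atoms: none
Why: Williamson ether synthesis of the alkoxide with the primary iodide gives the α-alkoxymethylstannane, the standard precursor of an alkoxymethyllithium.

Step 12
Reactants: 16 methyl (2R,5R)-5-formyl-2,8-dimethylnon-7-enoate; 22 tributyl({[2,5-bis(methoxymethoxy)phenyl]methoxy}methyl)stannane
Product: 24 methyl (2R,5R)-5-{2-[2,5-bis(methoxymethoxy)benzyloxy]-1-hydroxyethyl}-2,8-dimethylnon-7-enoate (both carbinol epimers), via alkoxymethyllithium 23 (not isolated)
Conditions: 22, n-BuLi, THF, −78 °C, 10 min; then 16, −78 °C; aq. NH4Cl at −78 °C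
Reagents that add atoms: none
Why: Tin–lithium exchange gives the α-alkoxymethyllithium, which adds to the aldehyde at −78 °C much faster than to the α-branched methyl ester; the new carbinol centre forms without control and is removed in step 13.

Step 13
Reactants: 24 methyl (2R,5R)-5-{2-[2,5-bis(methoxymethoxy)benzyloxy]-1-hydroxyethyl}-2,8-dimethylnon-7-enoate
Product: 25 methyl (2R,5R)-5-{2-[2,5-bis(methoxymethoxy)benzyloxy]acetyl}-2,8-dimethylnon-7-enoate
Conditions: Dess–Martin periodinane, NaHCO3, CH2Cl2, rt
Reagents that add atoms: none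
Why: Dess–Martin oxidation of the secondary alcohol gives the α-alkoxy ketone under buffered, non-enolising conditions, and both carbinol epimers converge on one ketone.

Step 14
Reactants: 25 methyl (2R,5R)-5-{2-[2,5-bis(methoxymethoxy)benzyloxy]acetyl}-2,8-dimethylnon-7-enoate; 26 trimethylsilyldiazomethane
Product: 30 methyl (2R,5R)-5-{5-[2,5-bis(methoxymethoxy)phenyl]-2,5-dihydrofuran-3-yl}-2,8-dimethylnon-7-enoate (both epimers at the ring CH), via lithio(trimethylsilyl)diazomethane 27 (not isolated), via diazoalkene 28 (not isolated), via alkylidene carbene 29 (not isolated)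
Conditions: 26, n-BuLi, THF, −78 °C, 30 min; then 25, −78 → 0 °C; aq. NH4Cl
Reagents that add atoms: none
Why: Lithiated trimethylsilyldiazomethane 27 adds to the ketone carbonyl and Peterson-type loss of lithium trimethylsilanolate gives diazoalkene 28 (this olefination creates the future furan C3=C4 bond), which loses N2 to the singlet alkylidene carbene 29. The carbene carbon inserts in a concerted step into the C–H bond five atoms away on the benzylic ether carbon, so the C2–C3 bond forms and the 2,5-dihydrofuran closes at carbon, not at oxygen, by a 1,5 C–H insertion through a five-membered transition state. The closest known reaction type is the conversion of α-alkoxy ketones into 2,5-dihydrofurans by alkylidene carbene generation with this reagent (Colvin-type olefination followed by 1,5 C–H insertion). The new ring CH(Ar) centre has no controlling element and needs none, since step 15 erases it, while the furylic centre (chain C5, α to the ketone) should be kept because carbonyl addition of the weakly basic reagent at −78 °C outruns enolisation. The step needs chemoselectivity among three 1,5 sites and two carbonyl groups: the targeted C–H is both benzylic and α to the ether oxygen, the most activated class for this insertion, whereas the chain C3 methylene is unactivated and addition to the prenyl alkene would give a strained bicyclo[3.1.0]hex-1-ene, and the ketone is far more electrophilic than the α-branched methyl ester at low temperature.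

Step 15
Reactants: 30 methyl (2R,5R)-5-{5-[2,5-bis(methoxymethoxy)phenyl]-2,5-dihydrofuran-3-yl}-2,8-dimethylnon-7-enoate
Product: 31 methyl (2R,5R)-5-{5-[2,5-bis(methoxymethoxy)phenyl]furan-3-yl}-2,8-dimethylnon-7-enoate
Conditions: DDQ (1.1 equiv), toluene, rt
Reagents that add atoms: none
Why: DDQ dehydrogenation, by hydride abstraction from the ring CH that is benzylic, allylic and α to oxygen followed by loss of a proton, aromatises the dihydrofuran and removes the uncontrolled ring stereocentre, and one equivalent at room temperature should spare the prenyl group and the protected hydroquinone.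

Step 16
Reactants: 31 methyl (2R,5R)-5-{5-[2,5-bis(methoxymethoxy)phenyl]furan-3-yl}-2,8-dimethylnon-7-enoate
Product: 32 (2R,5R)-5-{5-[2,5-bis(methoxymethoxy)phenyl]furan-3-yl}-2,8-dimethylnon-7-enoic acid
Conditions: LiOH·H2O, THF/MeOH/H2O, rt; then cold dilute HCl to pH 4
Reagents that add atoms: lithium hydroxide, [Li+].[OH-]
Why: Saponification of the methyl ester leaves the MOM acetals, the furan and the alkene untouched, and hydrolysis of an α-branched ester is faster than its enolisation, so C2 should be kept.

Step 17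
Reactants: 32 (2R,5R)-5-{5-[2,5-bis(methoxymethoxy)phenyl]furan-3-yl}-2,8-dimethylnon-7-enoic acid
Product: 33 (2R,5R)-5-[5-(2,5-dihydroxyphenyl)furan-3-yl]-2,8-dimethylnon-7-enoic acid
Conditions: 2 M aq. HCl, i-PrOH/THF, 40 °C, under argon
Reagents that add atoms: none
Why: Acid-catalysed acetal hydrolysis of the two aryl MOM ethers frees the hydroquinone last and under non-oxidising conditions, and isopropanol in place of methanol keeps the hindered free acid from Fischer esterification.

**Compound list**

1 | hept-6-enoic acid | C=CCCCCC(=O)O | starting material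
2 | (R)-4-benzyl-1,3-oxazolidin-2-one | O=C1N[C@H](Cc2ccccc2)CO1 | starting material
3 | hept-6-enoic pivalic anhydride (not isolated) | C=CCCCCC(=O)OC(=O)C(C)(C)C | intermediate
4 | (4R)-4-benzyl-3-(hept-6-enoyl)-1,3-oxazolidin-2-one | C=CCCCCC(=O)N1[C@H](Cc2ccccc2)COC1=O | intermediate
5 | sodium Z-enolate of 4 (not isolated) | [Na+].C=CCCC/C=C(\[O-])N1[C@H](Cc2ccccc2)COC1=O | intermediate
6 | (4R)-4-benzyl-3-[(2R)-2-methylhept-6-enoyl]-1,3-oxazolidin-2-one | C=CCCC[C@@H](C)C(=O)N1[C@H](Cc2ccccc2)COC1=O | intermediate
7 | methyl (2R)-2-methylhept-6-enoate | C=CCCC[C@@H](C)C(=O)OC | intermediate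
8 | (5R)-6-methoxy-5-methyl-6-oxohexanoic acid | O=C(O)CCC[C@@H](C)C(=O)OC | intermediate
9 | (S)-4-benzyl-1,3-oxazolidin-2-one | O=C1N[C@@H](Cc2ccccc2)CO1 | starting material
10 | (5R)-6-methoxy-5-methyl-6-oxohexanoic pivalic anhydride (not isolated) | CC(C)(C)C(=O)OC(=O)CCC[C@@H](C)C(=O)OC | intermediate
11 | methyl (2R)-6-[(4S)-4-benzyl-2-oxo-1,3-oxazolidin-3-yl]-2-methyl-6-oxohexanoate | COC(=O)[C@H](C)CCCC(=O)N1[C@@H](Cc2ccccc2)COC1=O | intermediate
12 | 1-bromo-3-methylbut-2-ene (prenyl bromide) | CC(C)=CCBr | starting material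
13 | sodium Z-enolate of 11 (not isolated) | [Na+].COC(=O)[C@H](C)CC/C=C(\[O-])N1[C@@H](Cc2ccccc2)COC1=O | intermediate
14 | methyl (2R,5R)-5-{[(4S)-4-benzyl-2-oxo-1,3-oxazolidin-3-yl]carbonyl}-2,8-dimethylnon-7-enoate | CC(C)=CC[C@@H](CC[C@@H](C)C(=O)OC)C(=O)N1[C@@H](Cc2ccccc2)COC1=O | intermediate
15 | methyl (2R,5R)-5-(hydroxymethyl)-2,8-dimethylnon-7-enoate | CC(C)=CC[C@@H](CC[C@@H](C)C(=O)OC)CO | intermediate
16 | methyl (2R,5R)-5-formyl-2,8-dimethylnon-7-enoate | CC(C)=CC[C@@H](CC[C@@H](C)C(=O)OC)C=O | intermediate
17 | 2,5-dihydroxybenzaldehyde | O=Cc1cc(O)ccc1O | starting material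
18 | 2,5-bis(methoxymethoxy)benzaldehyde | O=Cc1cc(OCOC)ccc1OCOC | intermediate
19 | [2,5-bis(methoxymethoxy)phenyl]methanol | OCc1cc(OCOC)ccc1OCOC | intermediate
20 | tributyl(iodomethyl)stannane | CCCC[Sn](CCCC)(CCCC)CI | starting material
21 | sodium [2,5-bis(methoxymethoxy)phenyl]methanolate (not isolated) | [Na+].[O-]Cc1cc(OCOC)ccc1OCOC | intermediate
22 | tributyl({[2,5-bis(methoxymethoxy)phenyl]methoxy}methyl)stannane | CCCC[Sn](CCCC)(CCCC)COCc1cc(OCOC)ccc1OCOC | intermediate
23 | {[2,5-bis(methoxymethoxy)benzyl]oxy}methyllithium (not isolated) | [Li]COCc1cc(OCOC)ccc1OCOC | intermediate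
24 | methyl (2R,5R)-5-{2-[2,5-bis(methoxymethoxy)benzyloxy]-1-hydroxyethyl}-2,8-dimethylnon-7-enoate (both carbinol epimers) | CC(C)=CC[C@@H](CC[C@@H](C)C(=O)OC)C(O)COCc1cc(OCOC)ccc1OCOC | intermediate
25 | methyl (2R,5R)-5-{2-[2,5-bis(methoxymethoxy)benzyloxy]acetyl}-2,8-dimethylnon-7-enoate | CC(C)=CC[C@@H](CC[C@@H](C)C(=O)OC)C(=O)COCc1cc(OCOC)ccc1OCOC | intermediate
26 | trimethylsilyldiazomethane | C[Si](C)(C)C=[N+]=[N-] | starting material
27 | lithio(trimethylsilyl)diazomethane (not isolated) | C[Si](C)(C)C([Li])=[N+]=[N-] | intermediate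
28 | diazoalkene, methyl (2R,5R)-5-{3-[2,5-bis(methoxymethoxy)benzyloxy]-1-diazoprop-1-en-2-yl}-2,8-dimethylnon-7-enoate (not isolated) | CC(C)=CC[C@@H](CC[C@@H](C)C(=O)OC)C(COCc1cc(OCOC)ccc1OCOC)=C=[N+]=[N-] | intermediate
29 | alkylidene carbene from 28 by loss of N2 (not isolated) | CC(C)=CC[C@@H](CC[C@@H](C)C(=O)OC)C(COCc1cc(OCOC)ccc1OCOC)=[C] | intermediate
30 | methyl (2R,5R)-5-{5-[2,5-bis(methoxymethoxy)phenyl]-2,5-dihydrofuran-3-yl}-2,8-dimethylnon-7-enoate (both epimers at the ring CH) | CC(C)=CC[C@@H](CC[C@@H](C)C(=O)OC)C1=CC(c2cc(OCOC)ccc2OCOC)OC1 | intermediate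
31 | methyl (2R,5R)-5-{5-[2,5-bis(methoxymethoxy)phenyl]furan-3-yl}-2,8-dimethylnon-7-enoate | CC(C)=CC[C@@H](CC[C@@H](C)C(=O)OC)c1coc(-c2cc(OCOC)ccc2OCOC)c1 | intermediate
32 | (2R,5R)-5-{5-[2,5-bis(methoxymethoxy)phenyl]furan-3-yl}-2,8-dimethylnon-7-enoic acid | CC(C)=CC[C@@H](CC[C@@H](C)C(=O)O)c1coc(-c2cc(OCOC)ccc2OCOC)c1 | intermediate
33 | (2R,5R)-5-[5-(2,5-dihydroxyphenyl)furan-3-yl]-2,8-dimethylnon-7-enoic acid | CC(C)=CC[C@@H](CC[C@@H](C)C(=O)O)c1coc(-c2cc(O)ccc2O)c1 | target

**Step count and risk**

Total step count: 17. Longest linear sequence: 14 steps (steps 1–8, then 12–17); steps 9–11 prepare the aryl fragment.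

Steps most likely to fail:

1. Step 14. The carbene may be diverted into addition to the prenyl alkene or insertion into the chain methylene, the lithium reagent may attack the methyl ester, or the ketone may enolise and C5 epimerise.
 - Fallback: the furan is closed by cyclodehydration of a 3-alkyne-1,2-diol. It sets out from aldehyde 16 (with 18 and 20) and comes back at furan 31, so step 15 is not needed.
 - 4-Methoxybenzyl alcohol is alkylated with 20 (NaH, THF/DMF) to tributyl{[(4-methoxybenzyl)oxy]methyl}stannane F1.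
 - F1 is transmetalated with n-BuLi at −78 °C and added to 16 to give methyl (2R,5R)-5-{1-hydroxy-2-[(4-methoxybenzyl)oxy]ethyl}-2,8-dimethylnon-7-enoate F2.
 - Dess–Martin oxidation gives methyl (2R,5R)-5-{[(4-methoxybenzyl)oxy]acetyl}-2,8-dimethylnon-7-enoate F3.
 - Aldehyde 18 is homologated with the Ohira–Bestmann reagent (K2CO3, MeOH) to 2-ethynyl-1,4-bis(methoxymethoxy)benzene F4.
 - F4 is deprotonated with n-BuLi (THF, −78 °C) and added to F3 to give methyl (2R,5R)-5-{4-[2,5-bis(methoxymethoxy)phenyl]-2-hydroxy-1-[(4-methoxybenzyl)oxy]but-3-yn-2-yl}-2,8-dimethylnon-7-enoate F5.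
 - DDQ in CH2Cl2/pH 7 buffer removes the 4-methoxybenzyl group to give methyl (2R,5R)-5-{4-[2,5-bis(methoxymethoxy)phenyl]-1,2-dihydroxybut-3-yn-2-yl}-2,8-dimethylnon-7-enoate F6.
 - Ph3PAuCl/AgOTf (cat., THF, rt) then brings about 5-endo-dig attack of the primary hydroxyl on the alkyne and loss of water, which should give 31.

2. Step 12. The alkoxymethyllithium may undergo [1,2]-Wittig rearrangement or be protonated before it adds, the α-branched aldehyde may epimerise, or the ester may be attacked.
 - Fallback: the ether C–O bond is formed by carbenoid O–H insertion instead of the C–C bond by organolithium addition. It sets out from imide 14 and comes back at ketone 25, so steps 7, 8, 11, 12 and 13 are not needed.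
 - LiOH/H2O2 (THF/H2O, 0 °C) cleaves the auxiliary to (2R,5R)-6-methoxy-5-methyl-2-(3-methylbut-2-en-1-yl)-6-oxohexanoic acid F7.
 - (COCl)2 with catalytic DMF gives methyl (2R,5R)-5-(chlorocarbonyl)-2,8-dimethylnon-7-enoate F8.
 - Treatment with 26 (MeCN/THF, 0 °C) gives methyl (2R,5R)-5-(diazoacetyl)-2,8-dimethylnon-7-enoate F9.
 - Rh2(OAc)4 (cat., CH2Cl2, rt) with a several-fold excess of alcohol 19 should give 25; the excess alcohol favours O–H insertion over intramolecular cyclopropanation of the prenyl alkene.

3. Step 17. The prenyl alkene may be lost by acid-promoted hydration or cyclisation onto the furan, and the electron-rich arylfuran may degrade during slow aqueous acetal hydrolysis.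
 - Fallback: the order of the last two operations is reversed. It sets out from furan ester 31 and comes back at target 33.
 - The MOM groups are removed by acetal exchange with HCl in dry MeOH at 0 °C → rt, which is faster and milder than aqueous hydrolysis and harmless to the methyl ester, to give methyl (2R,5R)-5-[5-(2,5-dihydroxyphenyl)furan-3-yl]-2,8-dimethylnon-7-enoate F10.
 - The ester is then saponified with LiOH in degassed THF/H2O under argon in the presence of Na2S2O4 and acidified to give 33.

**Further compounds**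

F1 | step 14 | tributyl{[(4-methoxybenzyl)oxy]methyl}stannane | CCCC[Sn](CCCC)(CCCC)COCc1ccc(OC)cc1
F2 | step 14 | methyl (2R,5R)-5-{1-hydroxy-2-[(4-methoxybenzyl)oxy]ethyl}-2,8-dimethylnon-7-enoate (both carbinol epimers) | CC(C)=CC[C@@H](CC[C@@H](C)C(=O)OC)C(O)COCc1ccc(OC)cc1
F3 | step 14 | methyl (2R,5R)-5-{[(4-methoxybenzyl)oxy]acetyl}-2,8-dimethylnon-7-enoate | CC(C)=CC[C@@H](CC[C@@H](C)C(=O)OC)C(=O)COCc1ccc(OC)cc1
F4 | step 14 | 2-ethynyl-1,4-bis(methoxymethoxy)benzene | C#Cc1cc(OCOC)ccc1OCOC
F5 | step 14 | methyl (2R,5R)-5-{4-[2,5-bis(methoxymethoxy)phenyl]-2-hydroxy-1-[(4-methoxybenzyl)oxy]but-3-yn-2-yl}-2,8-dimethylnon-7-enoate (both carbinol epimers) | CC(C)=CC[C@@H](CC[C@@H](C)C(=O)OC)C(O)(COCc1ccc(OC)cc1)C#Cc1cc(OCOC)ccc1OCOC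
F6 | step 14 | methyl (2R,5R)-5-{4-[2,5-bis(methoxymethoxy)phenyl]-1,2-dihydroxybut-3-yn-2-yl}-2,8-dimethylnon-7-enoate (both carbinol epimers) | CC(C)=CC[C@@H](CC[C@@H](C)C(=O)OC)C(O)(CO)C#Cc1cc(OCOC)ccc1OCOC
F7 | step 12 | (2R,5R)-6-methoxy-5-methyl-2-(3-methylbut-2-en-1-yl)-6-oxohexanoic acid | CC(C)=CC[C@@H](CC[C@@H](C)C(=O)OC)C(=O)O
F8 | step 12 | methyl (2R,5R)-5-(chlorocarbonyl)-2,8-dimethylnon-7-enoate | CC(C)=CC[C@@H](CC[C@@H](C)C(=O)OC)C(Cl)=O
F9 | step 12 | methyl (2R,5R)-5-(diazoacetyl)-2,8-dimethylnon-7-enoate | CC(C)=CC[C@@H](CC[C@@H](C)C(=O)OC)C(=O)C=[N+]=[N-]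
F10 | step 17 | methyl (2R,5R)-5-[5-(2,5-dihydroxyphenyl)furan-3-yl]-2,8-dimethylnon-7-enoate | CC(C)=CC[C@@H](CC[C@@H](C)C(=O)OC)c1coc(-c2cc(O)ccc2O)c1
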